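**Retrosynthetic overview**

1. Ring numbering used below: C1 ketone, C2 oxirane carbon with the methyl, C3 oxirane CH, C4 CH2, C5 CH with the side chain, C6 CH with the ester. The hydroperoxide is made last by a singlet-oxygen ene reaction of a prenyl ketone; the side chain is grown from an acrolein acetal at C5 by allylboration, cross-metathesis and oxidation.
2. The C6 ester comes from enolate hydroxylation and acylation of the cis-epoxy ketone; the oxirane comes from 1,2-reduction, hydroxyl-directed epoxidation and re-oxidation of an (R)-5-substituted 2-methylcyclohex-2-enone, so C1, C2, C3 and C6 are all relayed from C5.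
3. Key disconnection, C1–C2 and C3–C4: the C2(CH3)=C3 unit of that enone is a propyne (used as a silylpropyne) that zerovalent nickel inserts into a C(=O)–CH2 bond of a 3-substituted cyclobutanone, while a chiral ligand chooses between the two enantiotopic bonds and so sets C5.
4. Enabling feature: C1(=O)–C2(CH3)–C3 is a 2-methylenone retron once the oxirane is removed, and the rest of the ring, C4–C5–C6–C1, carries a single substituent at C5 opposite C1, so it is a strained, mirror-symmetric 3-monosubstituted cyclobutanone.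
5. Ring order: four-membered ring (bought), six-membered ring (step 3), oxirane (step 6).

Key step: step 3

Remark: 2-bromo-3,3-diethoxyprop-1-ene (2-bromoacrolein diethyl acetal) is taken as a catalogue reagent.
Note: the CIP descriptor of C5 changes along the route only through priority changes; the centre is not touched after step 3.

**Step 1**
Reactants: 1 3-oxocyclobutane-1-carboxylic acid; 2 N-hydroxyphthalimide; 3 2-bromo-3,3-diethoxyprop-1-ene
Product: 7 3-(3,3-diethoxyprop-1-en-2-yl)cyclobutan-1-one, via phthalimidoyl ester 4 (not isolated), via alkenyllithium 5 (not isolated), via alkenylzinc chloride 6 (not isolated)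
Conditions: 1 + 2, iPrN=C=NiPr, DMAP (cat.), CH2Cl2, rt, then evaporation (crude 4); 3, t-BuLi (2 equiv), THF, −78 °C, then ZnCl2, −78 °C → rt (6); 4 + 6, Ni(acac)2 (10 mol%), 2,2'-bipyridine (10 mol%), THF/DMF, rt
Reagents that add atoms: 2-bromo-3,3-diethoxyprop-1-ene 3, C=C(Br)C(OCC)OCC
Why: Decarboxylative alkenylation of a redox-active ester: electron transfer from low-valent nickel releases CO2 and the 3-oxocyclobutyl radical, which is captured at nickel and coupled with the alkenyl group delivered from zinc; the organozinc does not add to the ketone, and no stereocentre arises because 7 has a mirror plane through C1 and C3 of the four-membered ring.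

**Step 2**
Reactants: 8 prop-1-yn-1-ylmagnesium bromide; 9 benzyl(chloro)dimethylsilane
Product: 10 benzyl(dimethyl)(prop-1-yn-1-yl)silane
Conditions: THF, 0 °C → rt
Reagents that add atoms: benzyl(chloro)dimethylsilane 9, C[Si](C)(Cl)Cc1ccccc1
Why: Silylation of an alkynyl Grignard reagent by substitution at silicon; the benzyldimethylsilyl group is chosen because it is later removed by fluoride far more easily than trimethylsilyl.

**Step 3**
Reactants: 7 3-(3,3-diethoxyprop-1-en-2-yl)cyclobutan-1-one; 10 benzyl(dimethyl)(prop-1-yn-1-yl)silane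
Product: 11 (5S)-3-[benzyl(dimethyl)silyl]-5-(3,3-diethoxyprop-1-en-2-yl)-2-methylcyclohex-2-en-1-one
Conditions: Ni(cod)2 (10 mol%), chiral BINOL- or TADDOL-derived phosphoramidite (20 mol%, ligand enantiomer chosen in a first screen for (5S)-11), 10 (1.5 equiv), toluene, 90 °C
Reagents that add atoms: benzyl(dimethyl)(prop-1-yn-1-yl)silane 10, CC#C[Si](C)(C)Cc1ccccc1
Why: Proposed new method: zerovalent nickel joins the ketone C=O of 7 and the alkyne of 10 by oxidative cyclization to a spiro oxanickelacyclopentene (C1–C2 forms, with the bulky silyl-bearing carbon on nickel and the methyl-bearing carbon on the carbonyl carbon), strain-driven β-carbon elimination then breaks one C(=O)–CH2 bond of the four-membered ring to give a seven-membered acyl/alkenyl/alkyl nickelacycle, and C(sp2)–C(sp3) reductive elimination forms C3–C4 and frees the catalyst. The closest known reactions are the Ni(cod)2/trialkylphosphine-catalysed intermolecular insertion of alkynes into cyclobutanones (two-carbon ring expansion), its regioselective silylalkyne version on azetidin-3-ones and oxetan-3-ones, and the nickel/chiral phosphoramidite-catalysed intramolecular alkene insertion into 3-substituted cyclobutanones, in which the ligand selects one of two enantiotopic C–C bonds; new here is ligand-controlled bond selection in the intermolecular alkyne insertion. The six-membered ring is closed by reductive elimination from the seven-membered metallacycle, a formal [4+2] ring expansion of the four-membered ring by C2 and C3. No stereocentre is made at a bond-forming atom: C5 becomes stereogenic because the chiral ligand decides which enantiotopic C(=O)–CH2 bond is cleaved. The step needs alkyne regioselectivity (secured by the silyl group), enantiotopic-bond selectivity (ligand) and chemoselectivity for the alkyne over the 1,1-disubstituted alkene of 7 (alkynes bind zerovalent nickel far more strongly, and the acetal is not an allylic leaving group without a Lewis acid).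

**Step 4**
Reactants: 11 (5S)-3-[benzyl(dimethyl)silyl]-5-(3,3-diethoxyprop-1-en-2-yl)-2-methylcyclohex-2-en-1-one
Product: 12 (5R)-5-(3,3-diethoxyprop-1-en-2-yl)-2-methylcyclohex-2-en-1-one
Conditions: Bu4NF (2.5 equiv), wet THF, 0 °C → rt
Reagents that add atoms: none
Why: Fluoride-induced protodesilylation of a benzyldimethylsilyl alkene: fluoride first cleaves the benzyl–silicon bond and the resulting fluorosilane is then protodesilylated under the same mild conditions, which leave the acetal and the non-epimerizable C5 centre untouched.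

**Step 5**
Reactants: 12 (5R)-5-(3,3-diethoxyprop-1-en-2-yl)-2-methylcyclohex-2-en-1-one
Product: 13 (1R,5R)-5-(3,3-diethoxyprop-1-en-2-yl)-2-methylcyclohex-2-en-1-ol (hydroxyl cis to the side chain)
Conditions: NaBH4, CeCl3·7H2O, EtOH, −40 → 0 °C
Reagents that add atoms: none
Why: Luche 1,2-reduction: axial hydride delivery to the half-chair with the C5 substituent pseudo-equatorial should give the pseudo-equatorial alcohol cis to that substituent, as in the reduction of carvone to cis-carveol, and ethanol as solvent keeps the diethyl acetal from exchanging.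

**Step 6**
Reactants: 13 (1R,5R)-5-(3,3-diethoxyprop-1-en-2-yl)-2-methylcyclohex-2-en-1-ol
Product: 14 (1R,2R,4S,6S)-4-(3,3-diethoxyprop-1-en-2-yl)-1-methyl-7-oxabicyclo[4.1.0]heptan-2-ol (oxirane, hydroxyl and side chain on the same face)
Conditions: VO(acac)2 (5 mol%), t-BuOOH (in decane), CH2Cl2, 0 °C → rt
Reagents that add atoms: tert-butyl hydroperoxide, CC(C)(C)OO
Why: Vanadium-catalysed hydroxyl-directed epoxidation: the vanadate ester of the allylic alcohol delivers oxygen to the ring alkene from the face of the hydroxyl, which sets both oxirane carbons cis to the hydroxyl and therefore cis to the C5 substituent, while the side-chain alkene has no free allylic hydroxyl and is left alone.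

**Step 7**
Reactants: 14 (1R,2R,4S,6S)-4-(3,3-diethoxyprop-1-en-2-yl)-1-methyl-7-oxabicyclo[4.1.0]heptan-2-ol
Product: 15 (1S,4R,6S)-4-(3,3-diethoxyprop-1-en-2-yl)-1-methyl-7-oxabicyclo[4.1.0]heptan-2-one
Conditions: Dess–Martin periodinane, NaHCO3, CH2Cl2, 0 °C → rt
Reagents that add atoms: none
Why: Dess–Martin oxidation of the secondary alcohol under buffered conditions gives the cis-epoxy ketone without touching the oxirane, the acetal or any stereocentre.

**Step 8**
Reactants: 15 (1S,4R,6S)-4-(3,3-diethoxyprop-1-en-2-yl)-1-methyl-7-oxabicyclo[4.1.0]heptan-2-one; 16 3-methylbutanoyl chloride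
Product: 19 (1S,3S,4S,6S)-4-(3,3-diethoxyprop-1-en-2-yl)-1-methyl-2-oxo-7-oxabicyclo[4.1.0]heptan-3-yl 3-methylbutanoate, via sodium enolate 17 (not isolated), via sodium alkoxide 18 (not isolated)
Conditions: NaN(SiMe3)2 (1.05 equiv), THF, −78 °C; 3-phenyl-2-(phenylsulfonyl)oxaziridine, −78 °C; then 16, −78 → 0 °C
Reagents that add atoms: 3-phenyl-2-(phenylsulfonyl)oxaziridine, O=S(=O)(c1ccccc1)N1OC1c1ccccc1; 3-methylbutanoyl chloride 16, CC(C)CC(=O)Cl
Why: Enolate hydroxylation with an N-sulfonyloxaziridine (Davis oxidation) followed by O-acylation in the same flask: only C6 can be deprotonated because C2 is quaternary, and the oxidant should approach the enolate anti to the adjacent C5 substituent and anti to the oxirane, which places the C6 oxygen trans to the side chain.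

**Step 9**
Reactants: 19 (1S,3S,4S,6S)-4-(3,3-diethoxyprop-1-en-2-yl)-1-methyl-2-oxo-7-oxabicyclo[4.1.0]heptan-3-yl 3-methylbutanoate
Product: 20 (1S,3S,4S,6S)-1-methyl-2-oxo-4-(3-oxoprop-1-en-2-yl)-7-oxabicyclo[4.1.0]heptan-3-yl 3-methylbutanoate
Conditions: PPTS (cat.), acetone/H2O (10:1), 40 °C
Reagents that add atoms: water, O
Why: Acid-catalysed acetal hydrolysis through an allyl-stabilized oxocarbenium ion, under conditions mild enough for the electron-poor α,β-epoxy ketone and the ester.

**Step 10**
Reactants: 20 (1S,3S,4S,6S)-1-methyl-2-oxo-4-(3-oxoprop-1-en-2-yl)-7-oxabicyclo[4.1.0]heptan-3-yl 3-methylbutanoate; 21 allylboronic acid pinacol ester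
Product: 23 (1S,3S,4S,6S)-4-(3-hydroxyhexa-1,5-dien-2-yl)-1-methyl-2-oxo-7-oxabicyclo[4.1.0]heptan-3-yl 3-methylbutanoate (both epimers at the carbinol carbon), via boronate ester 22 (not isolated)
Conditions: 21 (1.5 equiv), CH2Cl2, rt; then pH 7 buffer
Reagents that add atoms: allylboronic acid pinacol ester 21, C=CCB1OC(C)(C)C(C)(C)O1
Why: Allylboration through a closed six-membered transition state: the pinacol allylboronate adds 1,2 to the aldehyde but not to the ketone or the ester, and the configuration of the new carbinol centre does not matter because it is oxidized in step 12.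

**Step 11**
Reactants: 23 (1S,3S,4S,6S)-4-(3-hydroxyhexa-1,5-dien-2-yl)-1-methyl-2-oxo-7-oxabicyclo[4.1.0]heptan-3-yl 3-methylbutanoate; 24 2-methylbut-2-ene
Product: 25 (1S,3S,4S,6S)-4-(3-hydroxy-6-methylhepta-1,5-dien-2-yl)-1-methyl-2-oxo-7-oxabicyclo[4.1.0]heptan-3-yl 3-methylbutanoate (both epimers at the carbinol carbon)
Conditions: second-generation Grubbs catalyst (5 mol%), 24 (large excess), CH2Cl2, rt
Reagents that add atoms: 2-methylbut-2-ene 24, CC=C(C)C
Why: Olefin cross-metathesis with excess 2-methylbut-2-ene turns the monosubstituted alkene into the prenyl group, while the hindered 1,1-disubstituted alkene next to the ring should not take part.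

**Step 12**
Reactants: 25 (1S,3S,4S,6S)-4-(3-hydroxy-6-methylhepta-1,5-dien-2-yl)-1-methyl-2-oxo-7-oxabicyclo[4.1.0]heptan-3-yl 3-methylbutanoate
Product: 26 (1S,3S,4S,6S)-1-methyl-4-(6-methyl-3-oxohepta-1,5-dien-2-yl)-2-oxo-7-oxabicyclo[4.1.0]heptan-3-yl 3-methylbutanoate
Conditions: Dess–Martin periodinane, NaHCO3, CH2Cl2, 0 °C
Reagents that add atoms: none
Why: Dess–Martin oxidation of the allylic alcohol under buffered, base-free conditions removes the carbinol centre and should keep the β,γ-alkene out of conjugation.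

**Step 13**
Reactants: 26 (1S,3S,4S,6S)-1-methyl-4-(6-methyl-3-oxohepta-1,5-dien-2-yl)-2-oxo-7-oxabicyclo[4.1.0]heptan-3-yl 3-methylbutanoate
Product: 27 (1S,3S,4S,6S)-4-[(4E)-6-hydroperoxy-6-methyl-3-oxohepta-1,4-dien-2-yl]-1-methyl-2-oxo-7-oxabicyclo[4.1.0]heptan-3-yl 3-methylbutanoate (target, CNP0241468.1)
Conditions: O2 (1 atm), tetraphenylporphyrin (cat.), visible light, CH2Cl2, −20 °C
Reagents that add atoms: dioxygen, O=O
Why: Schenck ene reaction of singlet oxygen with the trisubstituted alkene: abstraction of a hydrogen from the CH2 next to the ketone shifts the double bond into conjugation as the (E)-alkene and places the hydroperoxide on the tertiary carbon, the electron-poor α-methylene ketone is inert, and the secondary allylic hydroperoxide from methyl abstraction is the expected by-product to be separated.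

**Compound list**

1 | 3-oxocyclobutane-1-carboxylic acid | O=C1CC(C1)C(=O)O | starting material
2 | N-hydroxyphthalimide | ON1C(=O)c2ccccc2C1=O | starting material
3 | 2-bromo-3,3-diethoxyprop-1-ene | C=C(Br)C(OCC)OCC | starting material
4 | 1,3-dioxoisoindolin-2-yl 3-oxocyclobutane-1-carboxylate | O=C1CC(C1)C(=O)ON1C(=O)c2ccccc2C1=O | intermediate (not isolated)
5 | (3,3-diethoxyprop-1-en-2-yl)lithium | [Li]C(=C)C(OCC)OCC | intermediate (not isolated)
6 | chloro(3,3-diethoxyprop-1-en-2-yl)zinc | Cl[Zn]C(=C)C(OCC)OCC | intermediate (not isolated)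
7 | 3-(3,3-diethoxyprop-1-en-2-yl)cyclobutan-1-one | C=C(C(OCC)OCC)C1CC(=O)C1 | intermediate
8 | prop-1-yn-1-ylmagnesium bromide | CC#C[Mg]Br | starting material
9 | benzyl(chloro)dimethylsilane | C[Si](C)(Cl)Cc1ccccc1 | starting material
10 | benzyl(dimethyl)(prop-1-yn-1-yl)silane | CC#C[Si](C)(C)Cc1ccccc1 | intermediate
11 | (5S)-3-[benzyl(dimethyl)silyl]-5-(3,3-diethoxyprop-1-en-2-yl)-2-methylcyclohex-2-en-1-one | C=C(C(OCC)OCC)[C@@H]1CC([Si](C)(C)Cc2ccccc2)=C(C)C(=O)C1 | intermediate
12 | (5R)-5-(3,3-diethoxyprop-1-en-2-yl)-2-methylcyclohex-2-en-1-one | C=C(C(OCC)OCC)[C@@H]1CC=C(C)C(=O)C1 | intermediate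
13 | (1R,5R)-5-(3,3-diethoxyprop-1-en-2-yl)-2-methylcyclohex-2-en-1-ol | C=C(C(OCC)OCC)[C@@H]1CC=C(C)[C@H](O)C1 | intermediate
14 | (1R,2R,4S,6S)-4-(3,3-diethoxyprop-1-en-2-yl)-1-methyl-7-oxabicyclo[4.1.0]heptan-2-ol | C=C(C(OCC)OCC)[C@@H]1C[C@@H]2O[C@]2(C)[C@H](O)C1 | intermediate
15 | (1S,4R,6S)-4-(3,3-diethoxyprop-1-en-2-yl)-1-methyl-7-oxabicyclo[4.1.0]heptan-2-one | C=C(C(OCC)OCC)[C@@H]1C[C@@H]2O[C@]2(C)C(=O)C1 | intermediate
16 | 3-methylbutanoyl chloride | CC(C)CC(=O)Cl | starting material
17 | sodium C1–C6 enolate of 15 | C=C(C(OCC)OCC)[C@@H]1C[C@@H]2O[C@]2(C)C([O-])=C1.[Na+] | intermediate (not isolated)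
18 | sodium alkoxide of the C6-hydroxy derivative of 15 (oxygen trans to the side chain) | C=C(C(OCC)OCC)[C@@H]1C[C@@H]2O[C@]2(C)C(=O)[C@H]1[O-].[Na+] | intermediate (not isolated)
19 | (1S,3S,4S,6S)-4-(3,3-diethoxyprop-1-en-2-yl)-1-methyl-2-oxo-7-oxabicyclo[4.1.0]heptan-3-yl 3-methylbutanoate | C=C(C(OCC)OCC)[C@@H]1C[C@@H]2O[C@]2(C)C(=O)[C@H]1OC(=O)CC(C)C | intermediate
20 | (1S,3S,4S,6S)-1-methyl-2-oxo-4-(3-oxoprop-1-en-2-yl)-7-oxabicyclo[4.1.0]heptan-3-yl 3-methylbutanoate | C=C(C=O)[C@@H]1C[C@@H]2O[C@]2(C)C(=O)[C@H]1OC(=O)CC(C)C | intermediate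
21 | allylboronic acid pinacol ester | C=CCB1OC(C)(C)C(C)(C)O1 | starting material
22 | pinacol boronate ester of 23 (boron on the carbinol oxygen) | C=C(C(CC=C)OB1OC(C)(C)C(C)(C)O1)[C@@H]1C[C@@H]2O[C@]2(C)C(=O)[C@H]1OC(=O)CC(C)C | intermediate (not isolated)
23 | (1S,3S,4S,6S)-4-(3-hydroxyhexa-1,5-dien-2-yl)-1-methyl-2-oxo-7-oxabicyclo[4.1.0]heptan-3-yl 3-methylbutanoate, both carbinol epimers | C=C(C(O)CC=C)[C@@H]1C[C@@H]2O[C@]2(C)C(=O)[C@H]1OC(=O)CC(C)C | intermediate
24 | 2-methylbut-2-ene | CC=C(C)C | starting material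
25 | (1S,3S,4S,6S)-4-(3-hydroxy-6-methylhepta-1,5-dien-2-yl)-1-methyl-2-oxo-7-oxabicyclo[4.1.0]heptan-3-yl 3-methylbutanoate, both carbinol epimers | C=C(C(O)CC=C(C)C)[C@@H]1C[C@@H]2O[C@]2(C)C(=O)[C@H]1OC(=O)CC(C)C | intermediate
26 | (1S,3S,4S,6S)-1-methyl-4-(6-methyl-3-oxohepta-1,5-dien-2-yl)-2-oxo-7-oxabicyclo[4.1.0]heptan-3-yl 3-methylbutanoate | C=C(C(=O)CC=C(C)C)[C@@H]1C[C@@H]2O[C@]2(C)C(=O)[C@H]1OC(=O)CC(C)C | intermediate
27 | (1S,3S,4S,6S)-4-[(4E)-6-hydroperoxy-6-methyl-3-oxohepta-1,4-dien-2-yl]-1-methyl-2-oxo-7-oxabicyclo[4.1.0]heptan-3-yl 3-methylbutanoate | C=C(C(=O)/C=C/C(C)(C)OO)[C@@H]1C[C@@H]2O[C@]2(C)C(=O)[C@H]1OC(=O)CC(C)C | target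

**Step count and risks**

Total step count: 13. Longest linear sequence: 12 steps (steps 1 and 3 to 13, from acid 1); step 2 is a one-step side branch.

Steps most likely to fail:

1. Step 3 (proposed new method). The ligand may discriminate poorly between the two enantiotopic C(=O)–CH2 bonds, or alkyne oligomerization may outrun insertion under the milder conditions a chiral ligand needs. Fallback with known chemistry, setting out from 7 (with 10) and coming back at 13: the ring expansion is run with the established achiral system (Ni(cod)2, PCy3, toluene, 100 °C) to give racemic silyl enone F1, and Bu4NF gives racemic enone F2. Reduction of F2 with catecholborane and (S)-2-methyl-CBS-oxazaborolidine is reagent-controlled and expected to give the (1R) carbinol from both enantiomers, so the racemate becomes two diastereomers: cis alcohol 13 and trans alcohol F3. These are separated by chromatography and 13 enters step 6. Enantiocontrol is thus moved from the C–C activation to a CBS reduction with separation of diastereomers.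

2. Step 13. Singlet oxygen may abstract hydrogen from the methyl group cis to the chain instead of from the CH2 next to the ketone, and the β,γ-alkene of 26 may slip into conjugation before it reacts. Fallback, setting out from 20 and coming back at 27: CH2=CHMgBr with CeCl3 in THF at −78 °C should add to the aldehyde in preference to the hindered ketone and give vinyl carbinol F4, and Dess–Martin oxidation gives divinyl ketone F5. Separately, 2-methylbut-3-en-2-ol is converted with H2O2 and catalytic H2SO4 into 2-methylbut-3-en-2-yl hydroperoxide F6, which is protected with 2-methoxypropene and PPTS as peroxyketal F7. Cross-metathesis of F5 with F7 (second-generation Hoveyda–Grubbs catalyst, CH2Cl2, 40 °C) gives protected hydroperoxide F8, in which the position of the peroxide and the (E)-alkene are fixed by the reagent. Aqueous acetic acid in THF then releases 27.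

3. Step 8. The enolate of the α,β-epoxy ketone may open or rearrange in a Favorskii-type process, facial selectivity may be incomplete, or the imine by-product may compete in the acylation. Fallback, setting out from 12 and coming back at 19: the C6 oxygen is installed before the oxirane exists. The cross-conjugated dienolate of 12 (LiN(iPr)2, THF, −78 °C) is hydroxylated with the same oxaziridine and acylated in the flask with 16 to give acyloxy enone F9, trans to the C5 substituent as with carvone. Luche reduction then gives allylic alcohol F10 (hydroxyl trans to the ester, cis to the side chain), VO(acac)2/t-BuOOH gives epoxy alcohol F11, and Dess–Martin oxidation gives 19.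

**Further compounds**

F1 | step 3 | racemic 3-[benzyl(dimethyl)silyl]-5-(3,3-diethoxyprop-1-en-2-yl)-2-methylcyclohex-2-en-1-one | C=C(C(OCC)OCC)C1CC([Si](C)(C)Cc2ccccc2)=C(C)C(=O)C1
F2 | step 3 | racemic 5-(3,3-diethoxyprop-1-en-2-yl)-2-methylcyclohex-2-en-1-one | C=C(C(OCC)OCC)C1CC=C(C)C(=O)C1
F3 | step 3 | (1R,5S)-5-(3,3-diethoxyprop-1-en-2-yl)-2-methylcyclohex-2-en-1-ol (hydroxyl trans to the side chain) | C=C(C(OCC)OCC)[C@H]1CC=C(C)[C@H](O)C1
F4 | step 13 | (1S,3S,4S,6S)-4-(3-hydroxypenta-1,4-dien-2-yl)-1-methyl-2-oxo-7-oxabicyclo[4.1.0]heptan-3-yl 3-methylbutanoate, both carbinol epimers | C=C(C(O)C=C)[C@@H]1C[C@@H]2O[C@]2(C)C(=O)[C@H]1OC(=O)CC(C)C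
F5 | step 13 | (1S,3S,4S,6S)-1-methyl-2-oxo-4-(3-oxopenta-1,4-dien-2-yl)-7-oxabicyclo[4.1.0]heptan-3-yl 3-methylbutanoate | C=C(C(=O)C=C)[C@@H]1C[C@@H]2O[C@]2(C)C(=O)[C@H]1OC(=O)CC(C)C
F6 | step 13 | 2-methylbut-3-en-2-yl hydroperoxide | C=CC(C)(C)OO
F7 | step 13 | 3-[(2-methoxypropan-2-yl)peroxy]-3-methylbut-1-ene | C=CC(C)(C)OOC(C)(C)OC
F8 | step 13 | (1S,3S,4S,6S)-4-{(4E)-6-[(2-methoxypropan-2-yl)peroxy]-6-methyl-3-oxohepta-1,4-dien-2-yl}-1-methyl-2-oxo-7-oxabicyclo[4.1.0]heptan-3-yl 3-methylbutanoate | C=C(C(=O)/C=C/C(C)(C)OOC(C)(C)OC)[C@@H]1C[C@@H]2O[C@]2(C)C(=O)[C@H]1OC(=O)CC(C)C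
F9 | step 8 | (1S,6S)-6-(3,3-diethoxyprop-1-en-2-yl)-3-methyl-2-oxocyclohex-3-en-1-yl 3-methylbutanoate (ester trans to the side chain) | C=C(C(OCC)OCC)[C@@H]1CC=C(C)C(=O)[C@H]1OC(=O)CC(C)C
F10 | step 8 | (1S,2S,6S)-6-(3,3-diethoxyprop-1-en-2-yl)-2-hydroxy-3-methylcyclohex-3-en-1-yl 3-methylbutanoate (hydroxyl trans to the ester, cis to the side chain) | C=C(C(OCC)OCC)[C@@H]1CC=C(C)[C@H](O)[C@H]1OC(=O)CC(C)C
F11 | step 8 | (1R,2R,3S,4S,6S)-4-(3,3-diethoxyprop-1-en-2-yl)-2-hydroxy-1-methyl-7-oxabicyclo[4.1.0]heptan-3-yl 3-methylbutanoate (oxirane cis to hydroxyl and side chain) | C=C(C(OCC)OCC)[C@@H]1C[C@@H]2O[C@]2(C)[C@H](O)[C@H]1OC(=O)CC(C)C
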